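The earlier runs and the new flask are simulated for an exercise.

Amounts first: the south flask holds 0.10 M of substrate against 0.150 M of coupling partner, so substrate is its limiting reagent. The south-east run, with 0.075 M of coupling partner, is short of the partner instead.

the same everywhere: substrate 0.10 M

| flask | coupling partner | remark | time |
|---|---|---|---|
| south | 0.15 M | the very flask that is asked about, followed so far |  |
| south-east | 0.075 M | run made earlier |  |
| flask | 0.150 M |  | 5.0 min |

| run | time / min | target / % |
|---|---|---|
| south | 0.417 | 48.5 |
| south | 0.667 | 44.2 |
| south | 1.00 | 42.3 |
| south | 2.00 | 36.6 |
| south | 3.00 | 35.8 |
| south | 5.00 | 37.0 |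
| south-east | 0.200 | 29.8 |
| south-east | 0.333 | 33.0 |
| south-east | 0.500 | 33.8 |
| south-east | 0.833 | 29.9 |
| south-east | 1.50 | 28.7 |
| south-east | 2.50 | 26.3 |

(readings scatter by 1 percentage point)

- target that was removed still counts
- additions bring no volume worth counting

- beta: at 5.0 min add substrate, 50.0% of the amount charged, then wait 5.0 min
- epsilon: at 5.0 min take out 90% of the target then present, then wait 5.0 min
- delta: at 5.0 min add coupling partner, 100% of the amount charged, then wait 5.0 min
- zeta: change nothing and wait 5.0 min more

1. target, in percent of the substrate first charged, at 5.0 min
2. what to do for the largest gain in target; "none" if nothing gains more than 2 percentage points (beta / epsilon / delta / zeta / none)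
3. target present, with what was taken out counted in, in percent of the substrate first charged, after epsilon
4. target present, with what was taken out counted in, in percent of the substrate first charged, after zeta

In the first instants coupling is fast: south already shows 48.5% target at 0.417 min, its first reading. In the middle, target sags to 36.6% at 2.00 min, and what it becomes is not read. At the end, south's last readings differ by 1.2 percentage points, about the scatter of 1 point, so south reads as resting.

South then gives 37.0%. This is the resting share s, the target at rest per amount of limiting reagent in the flask. South-east, a different limit, reads 35.1% at its last reading, 2.50 min, but its readings are still falling, so that figure is no resting value. As an estimate for these flasks, at this one temperature: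

c(target) ≈ s × min(c(substrate), c(coupling partner)), whole amounts counted

Applied to the options, in percent of the first charge:

- Zeta and delta: substrate stays limiting, so the estimate for target stays near 37.0%.
- Beta: 55.5%.
- Epsilon: 33.3% leaves, the remaining 66.7% of the substrate charge rests at share s, and the total is 58.0%.

So in this reckoning epsilon comes out ahead.

The forecast gives 36.5%, 36.5% after zeta and 56% after epsilon, slightly under this reckoning, and picks epsilon: “This is the best option under both models.”

    substrate + coupling partner ⇌ isomer of the product A (K = 20.0 L mol⁻¹, k = 0.290 L mol⁻¹ s⁻¹)
    target ⇌ isomer of the product B (K = 1.30, k = 0.0170 s⁻¹)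
    substrate + coupling partner ⇌ target (K = 97.0 L mol⁻¹, k = 0.850 L mol⁻¹ s⁻¹)

The flask gives 37.1%, and epsilon gains most, 21 points. At 5.00 min, free substrate stands at 6.94% of the charge, while isomer of the product B holds 47.5%. Epsilon ends at 58.1%, against 58.0% from the resting share.

A neighbour charged with 0.060 M of coupling partner has the partner as limiting reagent, and s gives 22.2% of target. The computed result is 21.8%.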